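**Conventions.** Atoms keep the target numbering: C1 (CH2), C2 (=CH), C3 (enol-ether carbon), C4 (C(CH3)OH), C5 (CH2), C6 (CHOAc), C7, C11 and C12 (β-carbon, α-carbon and carbonyl of the butenolide), C8 (γ-carbon), C9 (exocyclic =CH), C10 (C(CH3)–O), C13 (CH2OAc). Compounds are numbered 1–29 in the order in which they appear in the steps; the full list follows the steps.

Remark on the chemistry: compounds 20–26 are epimer mixtures at C8 (25 and 26 also at the transient sp3 centres), which is irrelevant because C8 ends trigonal. (R)-2-Methylglycidol (10) and (−)-B-allyldiisopinocampheylborane are taken as commercial.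

## Analysis of the target

The target is a germacrane-type ten-membered carbocycle (C1–C10) bridged by an oxygen between C3 and C10. O, C10, C1, C2 and C3 form a 2,3-dihydrofuran whose enol-ether bond C2=C3 is also an E alkene of the large ring. A butenolide is fused at C7–C8 (C7=C11, C12=O, ring oxygen on C8), and its γ-carbon C8 carries the exocyclic enol-lactone alkene C8=C9, with C10 cis to C7 (8E).

There are three stereocentres. The tertiary carbinol C4 (S) and the acetoxy carbon C6 (S) are 1,3-related and anti along C3–C7. The quaternary C10 (S) is insulated from them by trigonal carbons on both sides and has to be set on its own.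

The enol ether next to a tertiary allylic alcohol is labile to acid and to electrophilic oxidants. The cross-conjugated ylidene butenolide is labile to hydroxide and nucleophiles. The two acetates (C6, C13) must be told apart from the free C4 hydroxyl.

The main difficulty is the strained medium ring with two endocyclic alkenes and a one-atom bridge, for which direct carbon–carbon closure is unfavourable. The strategy rests on C8=C9 lying inside the ring between the lactone γ-carbon C8 and the neopentyl carbon C9. C8 is at the aldehyde oxidation level in a γ-hydroxybutenolide and accepts sulfur easily, and C9 is a primary carbon that can receive sulfur through an epoxide. An eleven-membered C8–SO2–C9 ring can therefore be closed by carbon–sulfur bond formation and contracted with loss of SO2.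

## Retrosynthetic reasoning

**Acetates last.** Target 29 is traced to triol 28 and then to the tris-silyl ether 27. Esters at C6 and C13 would not survive the hydroxide of the ring contraction. The tertiary C4 hydroxyl is not acylated under mild conditions, so a global desilylation followed by diacetylation is enough.

**C8=C9 by sulfur dioxide extrusion.** The alkene of 27 is cut and SO2 inserted, giving the eleven-membered sulfone 24. This replaces a ten-membered carbon–carbon closure by a contraction (through bromo sulfone 25 and episulfone 26) of a ring that was closed at sulfur. It creates no stereocentre, and the alkene geometry is fixed by the bicycle. The forward step must halogenate C8 and not C9, and must leave the lactone intact.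

**The enol ether is unmasked only now.** The C3–O bond of 24 is cut to give the ring alkyne 23 with a free C10 hydroxyl. An enol ether would not survive the acid used for ring closure at sulfur or the peracid used to reach the sulfone, and would compete with the furan during photo-oxygenation. The alkyne is inert to all three and is converted into the dihydrofuran by cycloisomerisation directly before the key step.

**Sulfone from sulfide, and ring closure at C8–S.** Sulfone 23 comes from sulfide 22, which is the cyclic O,S-acetal of thiol 21 with its own γ-hydroxybutenolide. The bond cut is C8–S, because it forms reversibly under acid and allows thermodynamic selection of the ring. The C4 oxygen must be silylated at this point, since a free C4 hydroxyl would take C8 in a six-membered O-acetal.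

**Sulfur and the hydroxybutenolide.** Thiol 21 is stored as thioacetate 20, because a thioester is inert during photo-oxygenation. The butenolide of 20 comes from the 2-silylfuran 19. The silyl group sits on C12, so that C12 becomes the carbonyl and C8 the hemiacetal carbon; an unsubstituted 3,4-dialkylfuran would give both regioisomers. The C9–S bond of 19 is cut to epoxide 17 and thioacetic acid 18. The epoxide carries the latent C9 electrophile and the C10 oxygen through the organometallic coupling, which no sulfur function would survive, and its opening avoids an SN2 reaction at a neopentyl centre.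

**C3–C4 fragment union.** Bis-silyl ether 17 comes from diol 16, which is cut at C3–C4 into methyl ketone 9 and epoxy alkyne 13 (used as acetylide 14 and cerium reagent 15). The C6 hydroxyl of 9 is left free on purpose: as a metal alkoxide it chelates the C4 carbonyl, and this is the only element that can direct the new C4 centre. A silyl ether would not chelate. Both hydroxyls of 16 are then silylated together.

**Furan ketone.** Ketone 9 comes by Wacker oxidation from homoallylic alcohol 8, whose C6 centre is set by reagent-controlled allylation of aldehyde 7. Aldehyde 7 comes from 3 by a C5-selective silylation through the in-situ aminal alkoxides 4–6, and 3 from the symmetric diol 1 through mono-ether 2.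

**Epoxy alkyne.** Compound 13 comes from tosylate 11 by acetylide opening of the epoxide and re-closure onto the tosylate carbon (through 12), and 11 from 10. No bond to the stereocentre is touched, so C10 comes from the chiral pool.

## Alternatives that were turned down

**Alternative 1:** The C10–O bond of the dihydrofuran is disconnected. In the forward step the enol oxygen of a C3 ketone adds across a preformed ten-membered ring to C10 of a C8-keto enone, giving bicycle A1 with the bridge and the C10 centre.

- For: no chiral building block is needed for C10, there is no sulfur or oxidation-state detour, A1 already carries both acetates, and the enol-lactone alkene would later come from a known enol lactonisation of the C8 ketone. On end-game simplicity it is stronger than the chosen route.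
- Against: it presupposes the ten-membered carbocycle, so the hardest problem is moved to an unspecified closure. Oxygen addition to a β,β-disubstituted enone that creates a quaternary C–O centre is reversible and weakly driven. The sense at C10 depends on ring conformation and enone geometry. A1 is a β-alkoxy ketone prone to β-elimination.
- Comparison: the chosen route takes C10 from the chiral pool and closes the ring by a carbon–sulfur bond.

**Alternative 2:** The C9–C10 bond is disconnected. A C9 alkenyl iodide on an (E)-iodomethylene butenolide is metalated with NiCl2 and CrCl2 and adds to a C10 methyl ketone, giving the ten-membered tertiary alcohol A2.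

- For: the C8=C9 geometry is fixed in the open chain and retained. On this point it is stronger than an extrusion whose geometry relies on ring strain. Ring and alkene arrive in one carbon–carbon bond formation, and the acetates are tolerated.
- Against: alkenylchromium reagents add poorly to ketones, and here a quaternary carbinol must form while a ten-membered ring closes. C10 is created without a nearby controlling element. The iodoylidene butenolide is a fragile electrophile toward low-valent metals. The dihydrofuran must still be made from the C3/C4 acetonide of A2 by deprotection, selective C3 oxidation, ketalisation and dehydration next to the ylidene butenolide.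
- Comparison: the chosen route gives certainty at C10 and an easier closure, at the price of a less precedented alkene-forming step.

**Alternative 3:** The C1–C10 bond is disconnected with C3–C8 re-formed, so the ten-membered ring comes from a cyclohexane. The potassium C3 alkoxide of a vinyl carbinol, whose neighbouring C8 carries the C9=C10 silyl enol ether, undergoes a [3,3] shift to the 3-keto ylidene butenolide A3.

- For: a concerted ring expansion avoids the entropic cost of medium-ring closure. On that point it is stronger than a high-dilution closure at sulfur. It delivers C8=C9, the C3 ketone and C10 in one event.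
- Against: the precursor has a quaternary spiro-lactone carbon C8 and needs defined configuration at C3, C4, C6 and C8 plus a geometrically pure silyl enol ether; it is harder to make than the target ring. The C3 alkoxide is β to the lactone oxygen on C8, so fragmentation competes. A fully substituted terminus slows the shift. Chair versus boat decides both C10 and the alkene geometry. The C10 silyl ether of A3 must afterwards be converted into the enol ether.
- Comparison: the chosen route is shorter to its key precursor and leaves only the alkene geometry to the key step.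

Key step: step 15

## Route

Step 1
Reactants: 1 3,4-bis(hydroxymethyl)furan
Product: 2 [4-({[tert-butyl(dimethyl)silyl]oxy}methyl)furan-3-yl]methanol
Conditions: NaH (1.0 equiv), THF, 0 °C to rt; TBSCl (1.0 equiv)
Reagents that add atoms: tert-butyl(chloro)dimethylsilane, CC(C)(C)[Si](C)(C)Cl
Why: Monosilylation of a symmetric diol through its sparingly soluble monosodium alkoxide; bis-ether and recovered diol can be recycled.

Step 2
Reactants: 2 [4-({[tert-butyl(dimethyl)silyl]oxy}methyl)furan-3-yl]methanol
Product: 3 4-({[tert-butyl(dimethyl)silyl]oxy}methyl)furan-3-carbaldehyde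
Conditions: MnO2 (excess), CH2Cl2, rt
Reagents that add atoms: none
Why: Selective oxidation of a furylic (benzylic-type) alcohol to the aldehyde with manganese dioxide; the silyl ether prevents lactol and lactone formation.

Step 3
Reactants: 3 4-({[tert-butyl(dimethyl)silyl]oxy}methyl)furan-3-carbaldehyde
Product: 7 4-({[tert-butyl(dimethyl)silyl]oxy}methyl)-5-(triethylsilyl)furan-3-carbaldehyde, via lithium morpholino alkoxide 4 (not isolated), via C5-lithiated alkoxide 5 (not isolated), via C5-silylated alkoxide 6 (not isolated)
Conditions: morpholine, n-BuLi, THF, −78 °C; 3; s-BuLi, −78 °C; Et3SiCl, −78 °C to rt; aq. NH4Cl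
Reagents that add atoms: chlorotriethylsilane, CC[Si](Cl)(CC)CC
Why: In-situ protection of the aldehyde as an α-amino alkoxide whose bulk blocks the neighbouring ring position, so directed α-lithiation of the furan occurs at C5 next to the CH2OTBS-bearing carbon; silylation and hydrolysis return the aldehyde. The silicon marks the future lactone carbonyl C12.

Step 4
Reactants: 7 4-({[tert-butyl(dimethyl)silyl]oxy}methyl)-5-(triethylsilyl)furan-3-carbaldehyde
Product: 8 (1S)-1-[4-({[tert-butyl(dimethyl)silyl]oxy}methyl)-5-(triethylsilyl)furan-3-yl]but-3-en-1-ol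
Conditions: (−)-Ipc2B(allyl), Et2O, −78 °C; then NaOH, H2O2, 0 °C
Reagents that add atoms: (−)-B-allyldiisopinocampheylborane, C=CCB([C@@H]1C[C@@H]2C[C@H]([C@H]1C)C2(C)C)[C@@H]1C[C@@H]2C[C@H]([C@H]1C)C2(C)C
Why: Brown allylation; the chair transition state of the reagent derived from (+)-α-pinene delivers allyl to the Si face of the aryl-type aldehyde and sets C6 as (S) by reagent control.

Step 5
Reactants: 8 (1S)-1-[4-({[tert-butyl(dimethyl)silyl]oxy}methyl)-5-(triethylsilyl)furan-3-yl]but-3-en-1-ol
Product: 9 (4S)-4-hydroxy-4-[4-({[tert-butyl(dimethyl)silyl]oxy}methyl)-5-(triethylsilyl)furan-3-yl]butan-2-one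
Conditions: PdCl2 (10 mol%), Cu(OAc)2, O2 (1 atm), DMA/H2O, rt
Reagents that add atoms: water, O
Why: Wacker oxidation of the terminal alkene of a homoallylic alcohol to the methyl ketone; the acetate-buffered copper co-oxidant avoids acid that could protodesilylate the furan or dehydrate the aldol.

Step 6
Reactants: 10 (R)-2-methylglycidol
Product: 11 [(2S)-2-methyloxiran-2-yl]methyl 4-methylbenzenesulfonate
Conditions: TsCl, Et3N, DMAP (cat.), CH2Cl2, 0 °C
Reagents that add atoms: 4-methylbenzenesulfonyl chloride, Cc1ccc(cc1)S(Cl)(=O)=O
Why: Sulfonylation of the primary alcohol; the stereocentre is untouched (the descriptor changes only because of the sequence rule).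

Step 7
Reactants: 11 [(2S)-2-methyloxiran-2-yl]methyl 4-methylbenzenesulfonate
Product: 13 (2S)-2-methyl-2-(prop-2-yn-1-yl)oxirane, via hydroxy tosylate 12 (not isolated)
Conditions: TMS-acetylene, n-BuLi, THF, −78 °C; BF3·OEt2; 11, −78 °C; then MeOH, K2CO3, rt
Reagents that add atoms: ethynyltrimethylsilane, C#C[Si](C)(C)C
Why: BF3-assisted acetylide opening of the epoxide at its CH2 terminus, then base-induced closure of the tertiary alkoxide onto the tosylate carbon and methanolysis of the C-silyl group; neither event touches the quaternary carbon, so the future C10 keeps its configuration. The volatile product is handled in solution.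

Step 8
Reactants: 13 (2S)-2-methyl-2-(prop-2-yn-1-yl)oxirane; 9 (4S)-4-hydroxy-4-[4-({[tert-butyl(dimethyl)silyl]oxy}methyl)-5-(triethylsilyl)furan-3-yl]butan-2-one
Product: 16 (1S,3S)-1-[4-({[tert-butyl(dimethyl)silyl]oxy}methyl)-5-(triethylsilyl)furan-3-yl]-3-methyl-6-[(2S)-2-methyloxiran-2-yl]hex-4-yne-1,3-diol, via lithium acetylide 14 (not isolated), via alkynylcerium dichloride 15 (not isolated)
Conditions: 13 (3 equiv), n-BuLi, THF, −78 °C; CeCl3 (anhydrous), −78 °C; 9, −78 to −40 °C; aq. NH4Cl
Reagents that add atoms: none
Why: Organocerium 1,2-addition to an enolisable ketone; the first equivalent converts the C6 hydroxyl into a cerium alkoxide that chelates the C4 carbonyl, and axial attack on this six-membered chelate with the furyl group equatorial should place 4-OH anti to 6-OH along C3–C7, i.e. (4S). The epoxide is not opened at −78 °C and is carried on as the latent C9 electrophile.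

Step 9
Reactants: 16 (1S,3S)-1-[4-({[tert-butyl(dimethyl)silyl]oxy}methyl)-5-(triethylsilyl)furan-3-yl]-3-methyl-6-[(2S)-2-methyloxiran-2-yl]hex-4-yne-1,3-diol
Product: 17 1,3-bis(triethylsilyl) ether of 16
Conditions: TESOTf (2.6 equiv), 2,6-lutidine, CH2Cl2, −78 to −40 °C
Reagents that add atoms: triethylsilyl trifluoromethanesulfonate, CC[Si](CC)(CC)OS(=O)(=O)C(F)(F)F
Why: Silyl triflate silylation of a secondary and a tertiary alcohol; the low temperature and premixed base keep the triflate from opening the epoxide. The C4 silyl ether later prevents the C4 oxygen from capturing C8.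

Step 10
Reactants: 17 1,3-bis(triethylsilyl) ether of 16; 18 thioacetic acid
Product: 19 S-[(2S,6S,8S)-8-[4-({[tert-butyl(dimethyl)silyl]oxy}methyl)-5-(triethylsilyl)furan-3-yl]-2-hydroxy-2,6-dimethyl-6,8-bis(triethylsilyloxy)oct-4-yn-1-yl] ethanethioate
Conditions: AcSH (3 equiv), Cs2CO3 (0.3 equiv), DMF (degassed, dark), rt to 40 °C
Reagents that add atoms: none
Why: SN2 opening of the 2,2-disubstituted epoxide by thioacetate at the CH2 carbon; this sets the C9–S bond without substitution at a neopentyl centre and frees the C10 hydroxyl. Excess acid buffers the alkoxide and suppresses S-to-O acetyl transfer.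

Step 11
Reactants: 19 S-[(2S,6S,8S)-8-[4-({[tert-butyl(dimethyl)silyl]oxy}methyl)-5-(triethylsilyl)furan-3-yl]-2-hydroxy-2,6-dimethyl-6,8-bis(triethylsilyloxy)oct-4-yn-1-yl] ethanethioate
Product: 20 S-[(2S,6S,8S)-8-[4-({[tert-butyl(dimethyl)silyl]oxy}methyl)-2-hydroxy-5-oxo-2,5-dihydrofuran-3-yl]-2-hydroxy-2,6-dimethyl-6,8-bis(triethylsilyloxy)oct-4-yn-1-yl] ethanethioate
Conditions: O2, hν (visible), tetraphenylporphyrin (cat.), CH2Cl2, −78 °C; then H2O, rt
Reagents that add atoms: dioxygen, O=O
Why: [4+2] photo-oxygenation of a 2-silylfuran; silyl migration in the endoperoxide makes the silicon-bearing carbon (C12) the lactone carbonyl and C8 the hemiacetal carbon, regiospecifically. Alkyne, thioester and silyl ethers do not react with singlet oxygen.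

Step 12
Reactants: 20 S-[(2S,6S,8S)-8-[4-({[tert-butyl(dimethyl)silyl]oxy}methyl)-2-hydroxy-5-oxo-2,5-dihydrofuran-3-yl]-2-hydroxy-2,6-dimethyl-6,8-bis(triethylsilyloxy)oct-4-yn-1-yl] ethanethioate
Product: 22 eleven-membered cyclic O,S-acetal (C8–S–C9 sulfide with ring alkyne C2≡C3), via seco thiol 21 (not isolated)
Conditions: K2CO3 (3 equiv), MeOH (degassed), 0 °C; AcOH; then CSA (0.3 equiv), 4 Å MS, CH2Cl2 (1 mM), rt
Reagents that add atoms: none
Why: Methanolysis frees the thiol; on acidification it adds to C8 of the hydroxybutenolide with loss of water, the known acid-catalysed conversion of γ-hydroxybutenolides into γ-alkylthio butenolides, run intramolecularly at high dilution and reversible, so oligomers can funnel to the ring. The C4 silyl ether blocks the six-membered O-acetal and no acid-labile enol ether is present yet.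

Step 13
Reactants: 22 eleven-membered cyclic O,S-acetal (C8–S–C9 sulfide with ring alkyne C2≡C3)
Product: 23 eleven-membered C8–SO2–C9 sulfone with ring alkyne C2≡C3 and free C10 hydroxyl
Conditions: mCPBA (2.6 equiv), NaHCO3, CH2Cl2, 0 °C to rt
Reagents that add atoms: 3-chloroperoxybenzoic acid, OOC(=O)c1cccc(Cl)c1
Why: Peracid oxidation of the sulfide through the sulfoxide to the sulfone; the alkyne and the electron-poor butenolide alkene do not react under these conditions.

Step 14
Reactants: 23 eleven-membered C8–SO2–C9 sulfone with ring alkyne C2≡C3 and free C10 hydroxyl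
Product: 24 eleven-membered C8–SO2–C9 sulfone with 3,10-epoxy bridge (2,3-dihydrofuran), 4,6-bis(triethylsilyl) 13-TBS ether
Conditions: [Au(PPh3)]NTf2 (5 mol%), 4 Å MS, CH2Cl2, 0 °C to rt; Et3N quench
Reagents that add atoms: none
Why: 5-endo-dig hydroalkoxylation of a homopropargylic alcohol catalysed by cationic monovalent gold: anti addition of the C10 hydroxyl to C3 of the activated alkyne and protodeauration at C2 give the dihydrofuran. Attack at C2 would require an oxetane and the C4 oxygen is silylated, so no other oxygen competes.

Step 15
Reactants: 24 eleven-membered C8–SO2–C9 sulfone with 3,10-epoxy bridge (2,3-dihydrofuran), 4,6-bis(triethylsilyl) 13-TBS ether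
Product: 27 4,6-bis(triethylsilyl) 13-(tert-butyldimethylsilyl) ether of the deacetylated target (8E), via 8-bromo sulfone 25 (not isolated), via episulfone 26 (not isolated)
Conditions: CBr2F2 (excess), KOH/Al2O3, t-BuOH/CH2Cl2, 0 °C to rt
Reagents that add atoms: none
Why: KOH on alumina removes the C8 proton, which is acidified by the sulfone and the butenolide (the anion is a 2-oxidofuran), and CBr2F2 transfers bromine to this carbanion to give 25. Deprotonation of the far less acidic C9 methylene then triggers the 1,3-elimination to the thiirane dioxide 26, which loses SO2 and leaves C8=C9. The closest known reaction type is the Ramberg–Bäcklund reaction with in situ halogenation, used for ring contraction of macrocyclic sulfones and for making exocyclic enol ethers from α-alkoxy sulfones. The ten-membered carbocycle forms by contraction of the eleven-membered thia-ring; the only ring closed in the step itself is the transient three-membered episulfone (3-exo-tet displacement of bromide). No new stereocentre remains, and the alkene geometry is set by the nine-membered ring O–C10–C9–C8–C7–C6–C5–C4–C3, which cannot hold a trans C8=C9, so C10 ends cis to C7. The step needs halogenation at C8 and not C9, which the large acidity difference secures. It also needs the C8 anion to form before hydroxide attacks the lactone, which the heterogeneous base, the low temperature and the hydroxide-resistant anionic furanolate should ensure. Both C8 epimers of 24 converge on the same product.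

Step 16
Reactants: 27 4,6-bis(triethylsilyl) 13-(tert-butyldimethylsilyl) ether of the deacetylated target (8E)
Product: 28 deacetylated target (4,6,13-triol)
Conditions: TBAF, AcOH (1:1), THF, 0 °C to rt
Reagents that add atoms: none
Why: Fluoride cleavage of all three silyl ethers; buffering with acetic acid protects the base-sensitive ylidene butenolide and the acid-sensitive enol ether.

Step 17
Reactants: 28 deacetylated target (4,6,13-triol)
Product: 29 CNP0144020.1 (target)
Conditions: Ac2O (2.5 equiv), pyridine, DMAP (5 mol%), CH2Cl2, 0 °C
Reagents that add atoms: acetic anhydride, CC(=O)OC(C)=O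
Why: Acylation of the primary C13 and secondary C6 hydroxyls; the hindered tertiary C4 hydroxyl is not acetylated at 0 °C with limited anhydride.

## Compound list

1 | 3,4-bis(hydroxymethyl)furan | OCc1cocc1CO | starting material
2 | [4-({[tert-butyl(dimethyl)silyl]oxy}methyl)furan-3-yl]methanol | OCc1cocc1CO[Si](C)(C)C(C)(C)C | intermediate
3 | 4-({[tert-butyl(dimethyl)silyl]oxy}methyl)furan-3-carbaldehyde | O=Cc1cocc1CO[Si](C)(C)C(C)(C)C | intermediate
4 | lithium [4-(TBS-oxymethyl)furan-3-yl](morpholin-4-yl)methanolate (aminal carbon racemic) | [Li]OC(N1CCOCC1)c1cocc1CO[Si](C)(C)C(C)(C)C | intermediate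
5 | C5-lithio derivative of 4 (lithium on the ring carbon next to the CH2OTBS-bearing carbon) | [Li]OC(N1CCOCC1)c1coc([Li])c1CO[Si](C)(C)C(C)(C)C | intermediate
6 | C5-triethylsilyl derivative of 4 | [Li]OC(N1CCOCC1)c1coc([Si](CC)(CC)CC)c1CO[Si](C)(C)C(C)(C)C | intermediate
7 | 4-({[tert-butyl(dimethyl)silyl]oxy}methyl)-5-(triethylsilyl)furan-3-carbaldehyde | O=Cc1coc([Si](CC)(CC)CC)c1CO[Si](C)(C)C(C)(C)C | intermediate
8 | (1S)-1-[4-(TBS-oxymethyl)-5-(triethylsilyl)furan-3-yl]but-3-en-1-ol | C=CC[C@H](O)c1coc([Si](CC)(CC)CC)c1CO[Si](C)(C)C(C)(C)C | intermediate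
9 | (4S)-4-hydroxy-4-[4-(TBS-oxymethyl)-5-(triethylsilyl)furan-3-yl]butan-2-one | CC(=O)C[C@H](O)c1coc([Si](CC)(CC)CC)c1CO[Si](C)(C)C(C)(C)C | intermediate
10 | (R)-2-methylglycidol, [(2R)-2-methyloxiran-2-yl]methanol | C[C@@]1(CO)CO1 | starting material
11 | [(2S)-2-methyloxiran-2-yl]methyl 4-methylbenzenesulfonate | C[C@@]1(COS(=O)(=O)c2ccc(C)cc2)CO1 | intermediate
12 | (2S)-2-hydroxy-2-methyl-5-(trimethylsilyl)pent-4-yn-1-yl 4-methylbenzenesulfonate | C[Si](C)(C)C#CC[C@](C)(O)COS(=O)(=O)c1ccc(C)cc1 | intermediate
13 | (2S)-2-methyl-2-(prop-2-yn-1-yl)oxirane | C#CC[C@@]1(C)CO1 | intermediate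
14 | lithium acetylide of 13 | [Li]C#CC[C@@]1(C)CO1 | intermediate
15 | alkynylcerium dichloride derived from 14 | Cl[Ce](Cl)C#CC[C@@]1(C)CO1 | intermediate
16 | (1S,3S)-1-[4-(TBS-oxymethyl)-5-(triethylsilyl)furan-3-yl]-3-methyl-6-[(2S)-2-methyloxiran-2-yl]hex-4-yne-1,3-diol (4S,6S,10S in target numbering) | C[C@@]1(CO1)CC#C[C@@](C)(O)C[C@H](O)c2coc([Si](CC)(CC)CC)c2CO[Si](C)(C)C(C)(C)C | intermediate
17 | 1,3-bis(triethylsilyl) ether of 16 | C[C@@]1(CO1)CC#C[C@@](C)(O[Si](CC)(CC)CC)C[C@H](O[Si](CC)(CC)CC)c2coc([Si](CC)(CC)CC)c2CO[Si](C)(C)C(C)(C)C | intermediate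
18 | thioacetic acid | CC(=O)S | starting material
19 | S-[(2S,6S,8S)-8-[4-(TBS-oxymethyl)-5-(triethylsilyl)furan-3-yl]-2-hydroxy-2,6-dimethyl-6,8-bis(triethylsilyloxy)oct-4-yn-1-yl] ethanethioate | CC(=O)SC[C@@](C)(O)CC#C[C@@](C)(O[Si](CC)(CC)CC)C[C@H](O[Si](CC)(CC)CC)c1coc([Si](CC)(CC)CC)c1CO[Si](C)(C)C(C)(C)C | intermediate
20 | γ-hydroxybutenolide from 19: S-[(2S,6S,8S)-8-[4-(TBS-oxymethyl)-2-hydroxy-5-oxo-2,5-dihydrofuran-3-yl]-2-hydroxy-2,6-dimethyl-6,8-bis(triethylsilyloxy)oct-4-yn-1-yl] ethanethioate (C8 anomers) | CC(=O)SC[C@@](C)(O)CC#C[C@@](C)(O[Si](CC)(CC)CC)C[C@H](O[Si](CC)(CC)CC)C1=C(CO[Si](C)(C)C(C)(C)C)C(=O)OC1O | intermediate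
21 | seco thiol: 20 with free C9–SH | SC[C@@](C)(O)CC#C[C@@](C)(O[Si](CC)(CC)CC)C[C@H](O[Si](CC)(CC)CC)C1=C(CO[Si](C)(C)C(C)(C)C)C(=O)OC1O | intermediate
22 | eleven-membered cyclic O,S-acetal: ring C8–S–C9–C10(CH3)(OH)–C1H2–C2≡C3–C4(CH3)(OTES)–C5H2–C6H(OTES)–C7, butenolide C7=C11(CH2OTBS)–C12(=O)–O–C8; (4S,6S,10S), C8 epimers | O=C1OC2SC[C@@](C)(O)CC#C[C@@](C)(O[Si](CC)(CC)CC)C[C@H](O[Si](CC)(CC)CC)C2=C1CO[Si](C)(C)C(C)(C)C | intermediate
23 | sulfone of 22 (C8–SO2–C9), ring alkyne, free C10–OH; (4S,6S,10S), C8 epimers | O=C1OC2S(=O)(=O)C[C@@](C)(O)CC#C[C@@](C)(O[Si](CC)(CC)CC)C[C@H](O[Si](CC)(CC)CC)C2=C1CO[Si](C)(C)C(C)(C)C | intermediate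
24 | key-step precursor: eleven-membered C8–SO2–C9 sulfone with 3,10-epoxy bridge (C2=C3 enol ether), 4,6-bis(triethylsilyl) 13-TBS ether; (4S,6S,10S), C8 epimers | O=C1OC2S(=O)(=O)C[C@]3(C)CC=C(O3)[C@@](C)(O[Si](CC)(CC)CC)C[C@H](O[Si](CC)(CC)CC)C2=C1CO[Si](C)(C)C(C)(C)C | intermediate
25 | 8-bromo derivative of 24 | O=C1OC2(Br)S(=O)(=O)C[C@]3(C)CC=C(O3)[C@@](C)(O[Si](CC)(CC)CC)C[C@H](O[Si](CC)(CC)CC)C2=C1CO[Si](C)(C)C(C)(C)C | intermediate
26 | episulfone: thiirane 1,1-dioxide spanning C8 and C9 on the ten-membered carbocycle | O=C1OC23C(S2(=O)=O)[C@]4(C)CC=C(O4)[C@@](C)(O[Si](CC)(CC)CC)C[C@H](O[Si](CC)(CC)CC)C3=C1CO[Si](C)(C)C(C)(C)C | intermediate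
27 | key-step product: 4,6-bis(triethylsilyl) 13-(tert-butyldimethylsilyl) ether of the deacetylated target; (4S,6S,10S,8E) | CC(C)(C)[Si](C)(C)OCC1=C2/C(=C\[C@]3(C)CC=C(O3)[C@@](C)(O[Si](CC)(CC)CC)C[C@@H]2O[Si](CC)(CC)CC)OC1=O | intermediate
28 | deacetylated target, 4,6,13-triol; (4S,6S,10S,8E) | OCC1=C2/C(=C\[C@]3(C)CC=C(O3)[C@@](C)(O)C[C@@H]2O)OC1=O | intermediate
29 | CNP0144020.1, 6,13-diacetate; (4S,6S,10S,8E) | CC(=O)OCC1=C2/C(=C\[C@]3(C)CC=C(O3)[C@@](C)(O)C[C@@H]2OC(C)=O)OC1=O | target

## Step count and least certain steps

Total step count: 17. Longest linear sequence: 15 steps (steps 1–5 and 8–17, from 1 to 29). The epoxy alkyne branch (steps 6–7) joins at step 8.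

**Step 15 (key step).** Four processes can divert it:
- hydroxide addition to the lactone carbonyl followed by loss of sulfinate from C8, which opens the sulfur bridge;
- bromine transfer to C11 of the ambident furanolate instead of C8;
- β-elimination of the C10–O bond from the C9 carbanion, which opens the dihydrofuran instead of closing the episulfone;
- hydroxide opening of the enol lactone once formed.

Fallback: the halogenation is separated from the elimination and hydroxide is removed. Starting from 24, kinetic deprotonation at C8 with LiHMDS in THF at −78 °C and quenching with hexachloroethane gives the isolable 8-chloro sulfone F1. Treatment of F1 with KOtBu in THF at −78 to −20 °C effects the 1,3-elimination and SO2 loss and returns to the route at 27.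

**Step 12.** Intermolecular thioacetalisation (oligomers) can outrun the eleven-membered closure. The free thiol can also be lost to disulfide or to radical addition onto the alkyne, and the tertiary C10 hydroxyl can ionise with sulfur participation under acid.

Fallback: sulfur is introduced already at the sulfone level and the ring is closed through a sulfinate. Starting from 17, sodium 3-methoxy-3-oxopropane-1-sulfinate opens the epoxide (DMF/H2O, NH4Cl, 70 °C) to the β-hydroxy sulfone ester F2. Photo-oxygenation as in step 11 gives the hydroxybutenolide sulfone ester F3. NaOMe in MeOH/THF at 0 °C releases the sulfinate by retro-Michael cleavage. After acidification with AcOH, the seco sulfinic acid F4 condenses with its own hydroxybutenolide at high dilution (S-attack on the aldehyde form, then lactonisation). This gives sulfone 23 directly, so steps 12 and 13 are bypassed and the route resumes at 23.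

**Step 14.** The 5-endo closure may be slow in the constrained ring. Adventitious water may add to the activated alkyne, and traces of acid may destroy the new enol ether.

Fallback: hydration is accepted and dehydration follows. Starting from 23, the same gold catalyst in wet THF gives the C3 hemiketal F5 (the C10 hydroxyl closes onto the C3 ketone). MsCl and Et3N in CH2Cl2 at 0 °C dehydrate F5 to the enol ether; only C2 carries a removable hydrogen. The route resumes at 24.

**Step 8.** Facial selectivity at C4 may be poor because the cerium alkoxide chelate is weak, and the aldolate may undergo retro-aldol cleavage.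

Fallback: the alkoxide is replaced by a bidentate ether chelate. Starting from 8, NaH and 4-methoxybenzyl chloride give the PMB ether F6. Wacker oxidation as in step 5 gives the β-PMB-oxy ketone F7. Addition of 15 to the cerium-chelated β-alkoxy ketone at −78 °C gives the tertiary alcohol F8. DDQ in wet CH2Cl2 (pH 7 buffer) removes the PMB group, and the route resumes at 16.

## Further compounds

F1 | step 15 | 8-chloro derivative of sulfone 24 | O=C1OC2(Cl)S(=O)(=O)C[C@]3(C)CC=C(O3)[C@@](C)(O[Si](CC)(CC)CC)C[C@H](O[Si](CC)(CC)CC)C2=C1CO[Si](C)(C)C(C)(C)C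
F2 | step 12 | methyl 3-{[(2S,6S,8S)-8-[4-(TBS-oxymethyl)-5-(triethylsilyl)furan-3-yl]-2-hydroxy-2,6-dimethyl-6,8-bis(triethylsilyloxy)oct-4-yn-1-yl]sulfonyl}propanoate | COC(=O)CCS(=O)(=O)C[C@@](C)(O)CC#C[C@@](C)(O[Si](CC)(CC)CC)C[C@H](O[Si](CC)(CC)CC)c1coc([Si](CC)(CC)CC)c1CO[Si](C)(C)C(C)(C)C
F3 | step 12 | γ-hydroxybutenolide derived from F2 (C8 anomers) | COC(=O)CCS(=O)(=O)C[C@@](C)(O)CC#C[C@@](C)(O[Si](CC)(CC)CC)C[C@H](O[Si](CC)(CC)CC)C1=C(CO[Si](C)(C)C(C)(C)C)C(=O)OC1O
F4 | step 12 | seco sulfinic acid (C9–SO2H) with γ-hydroxybutenolide | OS(=O)C[C@@](C)(O)CC#C[C@@](C)(O[Si](CC)(CC)CC)C[C@H](O[Si](CC)(CC)CC)C1=C(CO[Si](C)(C)C(C)(C)C)C(=O)OC1O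
F5 | step 14 | C3 hemiketal of the sulfone (3-hydroxy-3,10-epoxy bridge, C2 saturated) | O=C1OC2S(=O)(=O)C[C@]3(C)CCC(O)(O3)[C@@](C)(O[Si](CC)(CC)CC)C[C@H](O[Si](CC)(CC)CC)C2=C1CO[Si](C)(C)C(C)(C)C
F6 | step 8 | 4-methoxybenzyl ether of 8 | C=CC[C@H](OCc1ccc(OC)cc1)c1coc([Si](CC)(CC)CC)c1CO[Si](C)(C)C(C)(C)C
F7 | step 8 | (4S)-4-[(4-methoxybenzyl)oxy]-4-[4-(TBS-oxymethyl)-5-(triethylsilyl)furan-3-yl]butan-2-one | CC(=O)C[C@H](OCc1ccc(OC)cc1)c1coc([Si](CC)(CC)CC)c1CO[Si](C)(C)C(C)(C)C
F8 | step 8 | 1-O-(4-methoxybenzyl) ether of diol 16 | C[C@@]1(CO1)CC#C[C@@](C)(O)C[C@H](OCc2ccc(OC)cc2)c2coc([Si](CC)(CC)CC)c2CO[Si](C)(C)C(C)(C)C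
A1 | alternative 1 | 3,10-epoxy-bridged ten-membered C8 ketone with exocyclic C7=C11 alkylidene 2-(trimethylsilyl)ethyl ester, C4 triethylsilyl ether, 6,13-diacetate | C[Si](C)(C)CCOC(=O)/C(COC(C)=O)=C1\C(=O)C[C@]2(C)CC=C(O2)[C@@](C)(O[Si](CC)(CC)CC)C[C@@H]1OC(C)=O
A2 | alternative 2 | ten-membered C10 tertiary allylic alcohol with (E)-ylidene butenolide, C3/C4 acetonide, 6,13-diacetate | CC(=O)OCC1=C2/C(=C\[C@@](C)(O)CC[C@@H]3OC(C)(C)O[C@@]3(C)C[C@@H]2OC(C)=O)OC1=O
A3 | alternative 3 | ten-membered 3-keto ylidene butenolide with C10 TBS ether, C4 triethylsilyl ether, 6,13-bis(TBS) ether | CC(C)(C)[Si](C)(C)OCC1=C2/C(=C\[C@](O[Si](C)(C)C(C)(C)C)(C)CCC(=O)[C@@](C)(O[Si](CC)(CC)CC)C[C@@H]2O[Si](C)(C)C(C)(C)C)OC1=O
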